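The route rests on cutting C1–C10 in the cyclohexene (C1, C10, C11, C12, C13, C14; briarane numbering), where the C13=C14 alkene is allylic to the quaternary C1 and C9 hangs on C10. An Ireland–Claisen rearrangement of the enolate of a δ-lactone (ring O, C9–C13) carrying a Z-alkenyl group (C14=C1) on C13 makes this bond, closes the carbocycle, sets C1 and C10 and releases C9 as an acid in one operation. The precursor is a 4-methyl-5-(methoxymethoxy)-6-alkenyl lactone with C2 as a PMB-protected CH2OH. The ten-membered ring is closed later at C6–C7.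

Key step: step 9

Remark on numbering: briarane numbering is used; the lactone carbonyl is C18 and the methyl groups are C15 (on C1), C16 (on C5), C19 (on C17), C20 (on C11); the target is taken as 1S,2R,7S,8S,9R,10S,11R,12R,17R with a 5Z alkene.
Remark on design: C2 passes through the key step as CH2OPMB, so that the Z alkene comes from a stereospecific carbometalation and the product acid has no acid-labile neighbour. Ipc is isopinocampheyl from (−)-α-pinene.

Step 1
Reactants: 1 prop-2-yn-1-ol
Product: 3 (Z)-3-iodo-2-methylprop-2-en-1-ol, via alkenylmagnesium alkoxide 2 (not isolated)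
Conditions: MeMgBr (2.5 equiv), CuI (10 mol%), THF, −10 °C to rt; then I2, −10 °C
Reagents that add atoms: methylmagnesium bromide, C[Mg]Br; iodine, II
Why: Copper-catalysed anti-carbomagnesiation of the propargylic alkoxide (Duboudin reaction) puts methyl on the internal carbon and magnesium cis to CH2O, and iodinolysis with retention gives the Z iodide that later fixes both the C14=C1 and the C5=C6 geometry.

Step 2
Reactants: 3 (Z)-3-iodo-2-methylprop-2-en-1-ol
Product: 4 (Z)-1-iodo-3-[(4-methoxybenzyl)oxy]-2-methylprop-1-ene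
Conditions: NaH, PMBCl, n-Bu4NI (cat.), THF/DMF, 0 °C to rt
Reagents that add atoms: 4-methoxybenzyl chloride, COc1ccc(CCl)cc1
Why: Williamson etherification of a primary alkoxide; the iodoalkene has no β-hydrogen placed for elimination and keeps its geometry.

Step 3
Reactants: 4 (Z)-1-iodo-3-[(4-methoxybenzyl)oxy]-2-methylprop-1-ene
Product: 6 (Z)-4-[(4-methoxybenzyl)oxy]-3-methylbut-2-enal, via alkenyllithium 5 (not isolated)
Conditions: t-BuLi (2.05 equiv), Et2O, −78 °C; DMF; pH 7 buffer, 0 °C
Reagents that add atoms: N,N-dimethylformamide, CN(C)C=O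
Why: Iodine–lithium exchange and formylation of an alkenyllithium both proceed with retention, so the Z enal should form and is used cold and directly to avoid Z-to-E isomerisation.

Step 4
Reactants: 7 prop-2-en-1-ol
Product: 8 3-(methoxymethoxy)prop-1-ene
Conditions: MOMCl, i-Pr2NEt, CH2Cl2, 0 °C to rt
Reagents that add atoms: chloromethyl methyl ether, COCCl
Why: Standard O-alkylation of a primary alcohol with an α-chloro ether.

Step 5
Reactants: 6 (Z)-4-[(4-methoxybenzyl)oxy]-3-methylbut-2-enal; 8 3-(methoxymethoxy)prop-1-ene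
Product: 11 (3S,4S,5Z)-7-[(4-methoxybenzyl)oxy]-3-(methoxymethoxy)-6-methylhepta-1,5-dien-4-ol, via allylborane 9 (not isolated), via borinate 10 (not isolated)
Conditions: 8, s-BuLi, THF, −78 °C; (+)-Ipc2BOMe; BF3·OEt2; then 6, −78 °C; NaOH, H2O2, 0 °C to rt
Reagents that add atoms: none
Why: Brown asymmetric γ-alkoxyallylboration: the Z-alkoxyallylborane reacts through a chair to give the syn O,O pattern, and the isopinocampheyl groups from (−)-α-pinene direct attack to the Re face of the aldehyde, setting C13 and C12 (4S and 3S here).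

Step 6
Reactants: 11 (3S,4S,5Z)-7-[(4-methoxybenzyl)oxy]-3-(methoxymethoxy)-6-methylhepta-1,5-dien-4-ol; 12 acryloyl chloride
Product: 13 acrylate ester of 11 at the C13 hydroxyl
Conditions: i-Pr2NEt, DMAP (cat.), CH2Cl2, −20 to 0 °C
Reagents that add atoms: none
Why: O-acylation of a secondary allylic alcohol with an acid chloride at low temperature, which avoids conjugate addition to the acrylate.

Step 7
Reactants: 13 acrylate ester of 11
Product: 14 (5S,6S)-5-(methoxymethoxy)-6-{(Z)-3-[(4-methoxybenzyl)oxy]-2-methylprop-1-enyl}-5,6-dihydro-2H-pyran-2-one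
Conditions: second-generation Grubbs catalyst RuCl2(=CHPh)(H2IMes)(PCy3) (5 mol%), CH2Cl2 (0.01 M), 40 °C
Reagents that add atoms: none
Why: Ring-closing metathesis between the acrylate and the monosubstituted vinyl group gives the six-membered unsaturated lactone, the trisubstituted alkene being too hindered to take part.

Step 8
Reactants: 14 unsaturated lactone
Product: 15 (4R,5S,6S)-5-(methoxymethoxy)-4-methyl-6-{(Z)-3-[(4-methoxybenzyl)oxy]-2-methylprop-1-enyl}tetrahydro-2H-pyran-2-one
Conditions: Me2CuLi (from MeLi and CuI), Et2O, −78 °C; then aq. NH4Cl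
Reagents that add atoms: lithium dimethylcuprate, [Li+].C[Cu-]C
Why: Cuprate conjugate addition to the 5,6-dihydropyranone takes place anti to the adjacent C12 alkoxy group, setting C11 trans to C12–O, and at −78 °C it outruns SN2′ attack on the allylic lactone C–O bond.

Step 9
Reactants: 15 lactone (precursor of the key step)
Product: 18 (1S,2S,5R,6R)-5-(methoxymethoxy)-2-{[(4-methoxybenzyl)oxy]methyl}-2,6-dimethylcyclohex-3-ene-1-carboxylic acid, via silyl ketene acetal 16 (not isolated), via silyl ester 17 (not isolated)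
Conditions: LiN(i-Pr)2, TBSCl, DMPU, THF, −78 °C to rt; toluene, 105 °C; K2CO3, MeOH/H2O, then citric acid to pH 4
Reagents that add atoms: none
Why: Deprotonation at C10 and O-silylation give the cyclic silyl ketene acetal 16, which undergoes a concerted suprafacial [3,3] sigmatropic shift (Ireland–Claisen rearrangement) that makes C1–C10, breaks C13–O and moves the alkene to C13=C14, and hydrolysis of silyl ester 17 frees the C9 acid. The closest known reaction type is the Ireland–Claisen ring contraction of 6-alkenyl lactone silyl ketene acetals to cycloalkenecarboxylic acids. The cyclohexene is closed by sigmatropic reorganisation of a bicyclo[2.2.2]octane-like array (bridges O–C9, C11–C12 and C14–C1 between C10 and C13), not by an exo or endo attack, so the pericyclic ring has to be a boat. C10 is controlled by C13, because the new bond forms on the lactone face from which the allylic C–O bond departs, and C1 is controlled by the Z geometry of C14=C1, which in the boat puts the methyl group (trans to C13) cis to C9 and the CH2OPMB group trans to it. The selectivity needed is facial and boat over chair, and the two-atom C11–C12 tether secures both because the chair cannot be reached. C11 and C12 pass through unchanged, so four contiguous ring stereocentres result.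

Step 10
Reactants: 18 cyclohexene acid
Product: 19 [(1S,2S,5R,6R)-5-(methoxymethoxy)-2-{[(4-methoxybenzyl)oxy]methyl}-2,6-dimethylcyclohex-3-en-1-yl]methanol
Conditions: LiAlH4, THF, 0 °C to rt
Reagents that add atoms: none
Why: Hydride reduction of a hindered carboxylic acid to the primary alcohol, inert towards the ethers and the alkene.

Step 11
Reactants: 19 C9 primary alcohol
Product: 20 (1S,2S,5R,6R)-5-(methoxymethoxy)-2-{[(4-methoxybenzyl)oxy]methyl}-2,6-dimethylcyclohex-3-ene-1-carbaldehyde
Conditions: Dess–Martin periodinane, NaHCO3, CH2Cl2, 0 °C to rt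
Reagents that add atoms: none
Why: Buffered Dess–Martin oxidation gives the aldehyde without base, so C10 should not epimerise.

Step 12
Reactants: 21 methyl (S)-3-hydroxy-2-methylpropanoate
Product: 22 methyl (S)-3-[(tert-butyldimethylsilyl)oxy]-2-methylpropanoate
Conditions: TBSCl, imidazole, CH2Cl2, rt
Reagents that add atoms: tert-butyldimethylsilyl chloride, CC(C)(C)[Si](C)(C)Cl
Why: Standard silylation of a primary alcohol; the stereocentre (later C17) is untouched.

Step 13
Reactants: 22 silylated Roche ester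
Product: 23 (S)-3-[(tert-butyldimethylsilyl)oxy]-N-methoxy-N,2-dimethylpropanamide
Conditions: MeNH(OMe)·HCl, i-PrMgCl, THF, −20 °C
Reagents that add atoms: N,O-dimethylhydroxylamine hydrochloride, CNOC.Cl
Why: Aminolysis of the ester by the magnesium amide (Weinreb amide formation) is fast at −20 °C and does not enolise the α-stereocentre.

Step 14
Reactants: 23 Weinreb amide
Product: 24 (S)-4-[(tert-butyldimethylsilyl)oxy]-3-methylbutan-2-one
Conditions: MeMgBr, THF, 0 °C
Reagents that add atoms: methylmagnesium bromide, C[Mg]Br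
Why: Weinreb ketone synthesis; the chelated tetrahedral intermediate prevents over-addition.

Step 15
Reactants: 24 methyl ketone
Product: 26 (S)-4-[(tert-butyldimethylsilyl)oxy]-3-methylbut-1-en-2-yl trifluoromethanesulfonate, via potassium enolate 25 (not isolated)
Conditions: KN(SiMe3)2, THF, −78 °C; PhNTf2, −78 to 0 °C
Reagents that add atoms: N-phenylbis(trifluoromethanesulfonimide), O=S(=O)(N(c1ccccc1)S(=O)(=O)C(F)(F)F)C(F)(F)F
Why: Kinetic deprotonation with a bulky amide takes the methyl proton, so O-triflation gives the terminal enol triflate and leaves the methine stereocentre alone.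

Step 16
Reactants: 20 C9 aldehyde; 26 alkenyl triflate
Product: 27 C9 allylic alcohol (9R) with the C8 methylidene and the C17 side chain
Conditions: CrCl2 (4 equiv), NiCl2 (1 mol%), DMF, rt
Reagents that add atoms: none
Why: Nozaki–Hiyama–Kishi alkenylation is non-basic and aldehyde-selective, and Felkin–Anh addition anti to the quaternary C1, with the C10 hydrogen flanking the incoming nucleophile, should set C9 as R.

Step 17
Reactants: 27 C9 allylic alcohol
Product: 28 C9 tert-butyldimethylsilyl ether of 27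
Conditions: TBSOTf, 2,6-lutidine, CH2Cl2, −78 to 0 °C
Reagents that add atoms: tert-butyldimethylsilyl trifluoromethanesulfonate, CC(C)(C)[Si](C)(C)OS(=O)(=O)C(F)(F)F
Why: Silyl triflate with a hindered base silylates even a crowded secondary alcohol while MOM and PMB ethers survive.

Step 18
Reactants: 28 bis-silyl ether
Product: 29 C2 primary alcohol (PMB removed)
Conditions: DDQ, CH2Cl2/pH 7 buffer, 0 °C
Reagents that add atoms: none
Why: Oxidative cleavage of the electron-rich benzyl ether by DDQ leaves silyl ethers, the MOM ether and the alkenes untouched.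

Step 19
Reactants: 29 C2 primary alcohol
Product: 30 C2 aldehyde
Conditions: Dess–Martin periodinane, NaHCO3, CH2Cl2, 0 °C to rt
Reagents that add atoms: none
Why: Dess–Martin oxidation of a neopentyl alcohol to an aldehyde that has no α-hydrogen and so cannot epimerise.

Step 20
Reactants: 30 C2 aldehyde
Product: 31 C2 methyl carbinol (both C2 epimers)
Conditions: MeMgBr, THF, −78 °C
Reagents that add atoms: methylmagnesium bromide, C[Mg]Br
Why: Grignard addition brings in C3; the new centre is removed in the next step, so its configuration does not matter.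

Step 21
Reactants: 31 C2 methyl carbinol
Product: 32 C2 methyl ketone (C1–CO–CH3)
Conditions: Dess–Martin periodinane, NaHCO3, CH2Cl2, rt
Reagents that add atoms: none
Why: Dess–Martin oxidation of the secondary alcohol gives a ketone that can enolise only towards C3.

Step 22
Reactants: 3 (Z)-3-iodo-2-methylprop-2-en-1-ol
Product: 33 (Z)-3-bromo-1-iodo-2-methylprop-1-ene
Conditions: CBr4, PPh3, CH2Cl2, 0 °C
Reagents that add atoms: carbon tetrabromide, BrC(Br)(Br)Br
Why: Appel bromination of the primary allylic alcohol proceeds by SN2 without allylic transposition or loss of alkene geometry.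

Step 23
Reactants: 32 C2 methyl ketone; 33 (Z)-3-bromo-1-iodo-2-methylprop-1-ene
Product: 35 C2 ketone carrying the C3–C6 chain with the Z iodoalkene, via lithium enolate 34 (not isolated)
Conditions: LiN(i-Pr)2, THF, −78 °C; 33, DMPU, −78 to −20 °C
Reagents that add atoms: none
Why: Kinetic enolate alkylation: the ketone has a single enolisable position, and the primary allylic bromide reacts by SN2 to form C3–C4 with the alkenyl iodide untouched.

Step 24
Reactants: 35 alkylated C2 ketone
Product: 36 C2 alcohol (2R)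
Conditions: (S)-2-methyl-CBS-oxazaborolidine, catecholborane, toluene, −78 °C
Reagents that add atoms: none
Why: Corey–Bakshi–Shibata reduction: the (S)-catalyst distinguishes the quaternary C1 from the C3 methylene and should deliver hydride to give the 2R alcohol, and catecholborane at −78 °C does not hydroborate the alkenes.

Step 25
Reactants: 36 C2 alcohol
Product: 37 C2 acetate
Conditions: Ac2O, DMAP, pyridine, CH2Cl2, rt
Reagents that add atoms: acetic anhydride, CC(=O)OC(C)=O
Why: DMAP-catalysed acetylation installs the final C2 ester, which also protects this alcohol in the oxidations that follow.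

Step 26
Reactants: 37 C2 acetate
Product: 38 C7,C8 diol (8S)
Conditions: OsO4 (5 mol%), (DHQD)2PHAL or (DHQ)2PHAL (10 mol%, whichever is matched to 37), NMO, acetone/H2O, 0 °C
Reagents that add atoms: osmium tetroxide, O=[Os](=O)(=O)=O; N-methylmorpholine N-oxide, C[N+]1([O-])CCOCC1; water, O
Why: Ligand-accelerated osmium dihydroxylation should be fastest at the only alkene with a free terminus (C8=C7H2), and attack anti to C10 with the C9 silyloxy group inside (Kishi's empirical rule), matched by the ligand, should give the 8S tertiary alcohol.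

Step 27
Reactants: 38 C7,C8 diol
Product: 39 C7 aldehyde with free C8 hydroxyl
Conditions: SO3·pyridine, DMSO, i-Pr2NEt, CH2Cl2, 0 °C
Reagents that add atoms: none
Why: Parikh–Doering oxidation converts the primary alcohol of a primary/tertiary 1,2-diol into the α-hydroxy aldehyde without glycol cleavage, and C8 is non-enolisable.

Step 28
Reactants: 39 iodoalkene aldehyde
Product: 40 ten-membered carbocycle with C7 alcohol (7S)
Conditions: CrCl2 (10 equiv), NiCl2 (2 mol%), DMSO/THF, 0.003 M, slow addition, rt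
Reagents that add atoms: none
Why: Nozaki–Hiyama–Kishi ring closure: the Z alkenylchromium from C6–I adds only to the C7 aldehyde under high dilution, and chromium chelation between the C7 carbonyl and the C8 hydroxyl with approach of the tethered C6 from the C9 side should give the 7S alcohol.

Step 29
Reactants: 40 macrocyclic diol
Product: 41 triol with free C18 primary alcohol
Conditions: HF·pyridine, pyridine, THF, 0 °C
Reagents that add atoms: none
Why: Buffered HF·pyridine removes the unhindered primary silyl ether much faster than the secondary C9 silyl ether flanked by C8 and C10 (selective desilylation).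

Step 30
Reactants: 41 triol
Product: 43 γ-lactone (C18 carbonyl, O on C7) with C9 silyl ether, via lactol 42 (not isolated)
Conditions: Cu(MeCN)4OTf (5 mol%), 2,2′-bipyridine, TEMPO (cat.), N-methylimidazole, MeCN, air, rt
Reagents that add atoms: none
Why: Copper/nitroxyl aerobic oxidative lactonisation oxidises only the primary C18 alcohol, the aldehyde is trapped by the C7 hydroxyl (the C9 oxygen being blocked) and the lactol is oxidised on, without base that could epimerise C17.

Step 31
Reactants: 43 silylated lactone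
Product: 44 C9 alcohol
Conditions: HF·pyridine, THF, rt to 40 °C
Reagents that add atoms: none
Why: Acidic fluoride desilylation frees the hindered C9 alcohol without the basic conditions that would cause acyl migration or lactone opening.

Step 32
Reactants: 44 C9 alcohol
Product: 45 C2,C9 diacetate
Conditions: Ac2O, DMAP, Et3N, CH2Cl2, rt
Reagents that add atoms: acetic anhydride, CC(=O)OC(C)=O
Why: DMAP-catalysed acetylation takes the secondary C9 alcohol while the tertiary C8 alcohol is too hindered to react under these conditions.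

Step 33
Reactants: 45 diacetate MOM ether
Product: 46 C12 alcohol
Conditions: ZnBr2, n-PrSH, CH2Cl2, 0 °C
Reagents that add atoms: none
Why: Lewis acid/thiol cleavage of the MOM acetal is fast at 0 °C and tolerates acetates, the lactone and the tertiary alcohol.

Step 34
Reactants: 46 C12 alcohol
Product: 47 CNP0211702.1 (target)
Conditions: butyric anhydride, DMAP, Et3N, CH2Cl2, 0 °C to rt
Reagents that add atoms: butyric anhydride, CCCC(=O)OC(=O)CCC
Why: DMAP-catalysed esterification of the only remaining secondary alcohol gives the 12-butanoate.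

Compound list
1 | prop-2-yn-1-ol | C#CCO | starting material
2 | (Z)-3-(bromomagnesiooxy)-2-methylprop-1-enylmagnesium bromide | Br[Mg]OC/C(C)=C\[Mg]Br | intermediate
3 | (Z)-3-iodo-2-methylprop-2-en-1-ol | OC/C(C)=C\I | intermediate
4 | (Z)-1-iodo-3-[(4-methoxybenzyl)oxy]-2-methylprop-1-ene | COc1ccc(COC/C(C)=C\I)cc1 | intermediate
5 | (Z)-{3-[(4-methoxybenzyl)oxy]-2-methylprop-1-enyl}lithium | COc1ccc(COC/C(C)=C\[Li])cc1 | intermediate
6 | (Z)-4-[(4-methoxybenzyl)oxy]-3-methylbut-2-enal | O=C/C=C(/C)COCc1ccc(OC)cc1 | intermediate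
7 | prop-2-en-1-ol | C=CCO | starting material
8 | 3-(methoxymethoxy)prop-1-ene | C=CCOCOC | intermediate
9 | (Z)-[3-(methoxymethoxy)prop-2-enyl]diisopinocampheylborane | COCO/C=C\CB([C@H]1C[C@H]2C[C@@H]([C@@H]1C)C2(C)C)[C@H]1C[C@H]2C[C@@H]([C@@H]1C)C2(C)C | intermediate
10 | diisopinocampheylborinate of 11 | C=C[C@H](OCOC)[C@@H](OB([C@H]1C[C@H]2C[C@@H]([C@@H]1C)C2(C)C)[C@H]1C[C@H]2C[C@@H]([C@@H]1C)C2(C)C)/C=C(/C)COCc1ccc(OC)cc1 | intermediate
11 | (3S,4S,5Z)-7-[(4-methoxybenzyl)oxy]-3-(methoxymethoxy)-6-methylhepta-1,5-dien-4-ol | C=C[C@H](OCOC)[C@@H](O)/C=C(/C)COCc1ccc(OC)cc1 | intermediate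
12 | acryloyl chloride | C=CC(Cl)=O | starting material
13 | (3S,4S,5Z)-7-[(4-methoxybenzyl)oxy]-3-(methoxymethoxy)-6-methylhepta-1,5-dien-4-yl acrylate | C=C[C@H](OCOC)[C@@H](OC(=O)C=C)/C=C(/C)COCc1ccc(OC)cc1 | intermediate
14 | (5S,6S)-5-(methoxymethoxy)-6-{(Z)-3-[(4-methoxybenzyl)oxy]-2-methylprop-1-enyl}-5,6-dihydro-2H-pyran-2-one | O=C1C=C[C@H](OCOC)[C@@H](O1)/C=C(/C)COCc2ccc(OC)cc2 | intermediate
15 | (4R,5S,6S)-5-(methoxymethoxy)-4-methyl-6-{(Z)-3-[(4-methoxybenzyl)oxy]-2-methylprop-1-enyl}tetrahydro-2H-pyran-2-one | O=C1C[C@@H](C)[C@H](OCOC)[C@@H](O1)/C=C(/C)COCc2ccc(OC)cc2 | intermediate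
16 | tert-butyldimethylsilyl ketene acetal of 15 (C9=C10 in the ring) | CC(C)(C)[Si](C)(C)OC1=C[C@@H](C)[C@H](OCOC)[C@@H](O1)/C=C(/C)COCc2ccc(OC)cc2 | intermediate
17 | tert-butyldimethylsilyl ester of 18 | COCO[C@@H]1C=C[C@](C)(COCc2ccc(OC)cc2)[C@H]([C@H]1C)C(=O)O[Si](C)(C)C(C)(C)C | intermediate
18 | (1S,2S,5R,6R)-5-(methoxymethoxy)-2-{[(4-methoxybenzyl)oxy]methyl}-2,6-dimethylcyclohex-3-ene-1-carboxylic acid | COCO[C@@H]1C=C[C@](C)(COCc2ccc(OC)cc2)[C@H]([C@H]1C)C(O)=O | intermediate
19 | [(1S,2S,5R,6R)-5-(methoxymethoxy)-2-{[(4-methoxybenzyl)oxy]methyl}-2,6-dimethylcyclohex-3-en-1-yl]methanol | COCO[C@@H]1C=C[C@](C)(COCc2ccc(OC)cc2)[C@H]([C@H]1C)CO | intermediate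
20 | (1S,2S,5R,6R)-5-(methoxymethoxy)-2-{[(4-methoxybenzyl)oxy]methyl}-2,6-dimethylcyclohex-3-ene-1-carbaldehyde | COCO[C@@H]1C=C[C@](C)(COCc2ccc(OC)cc2)[C@H]([C@H]1C)C=O | intermediate
21 | methyl (S)-3-hydroxy-2-methylpropanoate | C[C@@H](CO)C(=O)OC | starting material
22 | methyl (S)-3-[(tert-butyldimethylsilyl)oxy]-2-methylpropanoate | C[C@@H](CO[Si](C)(C)C(C)(C)C)C(=O)OC | intermediate
23 | (S)-3-[(tert-butyldimethylsilyl)oxy]-N-methoxy-N,2-dimethylpropanamide | C[C@@H](CO[Si](C)(C)C(C)(C)C)C(=O)N(C)OC | intermediate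
24 | (S)-4-[(tert-butyldimethylsilyl)oxy]-3-methylbutan-2-one | C[C@@H](CO[Si](C)(C)C(C)(C)C)C(C)=O | intermediate
25 | potassium enolate of 24 (terminal) | C[C@@H](CO[Si](C)(C)C(C)(C)C)C(=C)O[K] | intermediate
26 | (S)-4-[(tert-butyldimethylsilyl)oxy]-3-methylbut-1-en-2-yl trifluoromethanesulfonate | C[C@@H](CO[Si](C)(C)C(C)(C)C)C(=C)OS(=O)(=O)C(F)(F)F | intermediate
27 | C9 allylic alcohol (9R): cyclohexene of 20 bearing CH(OH)–C(=CH2)–CH(CH3)–CH2OTBS on C10 | COCO[C@@H]1C=C[C@](C)(COCc2ccc(OC)cc2)[C@H]([C@H]1C)[C@@H](O)C(=C)[C@@H](C)CO[Si](C)(C)C(C)(C)C | intermediate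
28 | C9 tert-butyldimethylsilyl ether of 27 | COCO[C@@H]1C=C[C@](C)(COCc2ccc(OC)cc2)[C@H]([C@H]1C)[C@@H](O[Si](C)(C)C(C)(C)C)C(=C)[C@@H](C)CO[Si](C)(C)C(C)(C)C | intermediate
29 | C2 primary alcohol (28 without PMB) | COCO[C@@H]1C=C[C@](C)(CO)[C@H]([C@H]1C)[C@@H](O[Si](C)(C)C(C)(C)C)C(=C)[C@@H](C)CO[Si](C)(C)C(C)(C)C | intermediate
30 | C2 aldehyde | COCO[C@@H]1C=C[C@](C)(C=O)[C@H]([C@H]1C)[C@@H](O[Si](C)(C)C(C)(C)C)C(=C)[C@@H](C)CO[Si](C)(C)C(C)(C)C | intermediate
31 | C2 methyl carbinol (mixture of C2 epimers) | COCO[C@@H]1C=C[C@](C)(C(C)O)[C@H]([C@H]1C)[C@@H](O[Si](C)(C)C(C)(C)C)C(=C)[C@@H](C)CO[Si](C)(C)C(C)(C)C | intermediate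
32 | C2 methyl ketone | COCO[C@@H]1C=C[C@](C)(C(C)=O)[C@H]([C@H]1C)[C@@H](O[Si](C)(C)C(C)(C)C)C(=C)[C@@H](C)CO[Si](C)(C)C(C)(C)C | intermediate
33 | (Z)-3-bromo-1-iodo-2-methylprop-1-ene | BrC/C(C)=C\I | intermediate
34 | lithium enolate of 32 | COCO[C@@H]1C=C[C@](C)(C(=C)O[Li])[C@H]([C@H]1C)[C@@H](O[Si](C)(C)C(C)(C)C)C(=C)[C@@H](C)CO[Si](C)(C)C(C)(C)C | intermediate
35 | C2 ketone with C3–C6 chain ending in the (Z)-iodoalkene | COCO[C@@H]1C=C[C@](C)(C(=O)CC/C(C)=C\I)[C@H]([C@H]1C)[C@@H](O[Si](C)(C)C(C)(C)C)C(=C)[C@@H](C)CO[Si](C)(C)C(C)(C)C | intermediate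
36 | (2R)-alcohol from 35 | COCO[C@@H]1C=C[C@](C)([C@H](O)CC/C(C)=C\I)[C@H]([C@H]1C)[C@@H](O[Si](C)(C)C(C)(C)C)C(=C)[C@@H](C)CO[Si](C)(C)C(C)(C)C | intermediate
37 | (2R)-acetate of 36 | COCO[C@@H]1C=C[C@](C)([C@H](OC(C)=O)CC/C(C)=C\I)[C@H]([C@H]1C)[C@@H](O[Si](C)(C)C(C)(C)C)C(=C)[C@@H](C)CO[Si](C)(C)C(C)(C)C | intermediate
38 | C7,C8 diol (8S): 37 with C8(OH)–CH2OH in place of C8=CH2 | COCO[C@@H]1C=C[C@](C)([C@H](OC(C)=O)CC/C(C)=C\I)[C@H]([C@H]1C)[C@@H](O[Si](C)(C)C(C)(C)C)[C@@](O)(CO)[C@@H](C)CO[Si](C)(C)C(C)(C)C | intermediate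
39 | C7 aldehyde with free C8 hydroxyl | COCO[C@@H]1C=C[C@](C)([C@H](OC(C)=O)CC/C(C)=C\I)[C@H]([C@H]1C)[C@@H](O[Si](C)(C)C(C)(C)C)[C@@](O)(C=O)[C@@H](C)CO[Si](C)(C)C(C)(C)C | intermediate
40 | briarane carbocycle: 2-OAc, 5Z-ene, 7S-OH, 8-OH, 9-OTBS, 12-OMOM, C18-OTBS | COCO[C@@H]1C=C[C@@]2(C)[C@H]([C@H]1C)[C@@H](O[Si](C)(C)C(C)(C)C)[C@](O)([C@@H](C)CO[Si](C)(C)C(C)(C)C)[C@@H](O)/C=C(/C)CC[C@H]2OC(C)=O | intermediate
41 | 40 with free C18 primary alcohol | COCO[C@@H]1C=C[C@@]2(C)[C@H]([C@H]1C)[C@@H](O[Si](C)(C)C(C)(C)C)[C@](O)([C@@H](C)CO)[C@@H](O)/C=C(/C)CC[C@H]2OC(C)=O | intermediate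
42 | C18 lactol closed onto the C7 oxygen (anomers) | COCO[C@@H]1C=C[C@@]2(C)[C@H]([C@H]1C)[C@@H](O[Si](C)(C)C(C)(C)C)[C@@]1(O)[C@H](/C=C(/C)CC[C@H]2OC(C)=O)OC(O)[C@@H]1C | intermediate
43 | 18,7-lactone with 9-OTBS, 12-OMOM, 2-OAc | COCO[C@@H]1C=C[C@@]2(C)[C@H]([C@H]1C)[C@@H](O[Si](C)(C)C(C)(C)C)[C@@]1(O)[C@H](/C=C(/C)CC[C@H]2OC(C)=O)OC(=O)[C@@H]1C | intermediate
44 | 18,7-lactone with 9-OH, 12-OMOM, 2-OAc | COCO[C@@H]1C=C[C@@]2(C)[C@H]([C@H]1C)[C@@H](O)[C@@]1(O)[C@H](/C=C(/C)CC[C@H]2OC(C)=O)OC(=O)[C@@H]1C | intermediate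
45 | 2,9-diacetate with 12-OMOM | COCO[C@@H]1C=C[C@@]2(C)[C@H]([C@H]1C)[C@@H](OC(C)=O)[C@@]1(O)[C@H](/C=C(/C)CC[C@H]2OC(C)=O)OC(=O)[C@@H]1C | intermediate
46 | 2,9-diacetate with free 12-OH | O[C@@H]1C=C[C@@]2(C)[C@H]([C@H]1C)[C@@H](OC(C)=O)[C@@]1(O)[C@H](/C=C(/C)CC[C@H]2OC(C)=O)OC(=O)[C@@H]1C | intermediate
47 | CNP0211702.1: (1S,2R,5Z,7S,8S,9R,10S,11R,12R,17R)-2,9-diacetoxy-12-butanoyloxy-8-hydroxybriara-5,13-dien-18,7-olide | CCCC(=O)O[C@@H]1C=C[C@@]2(C)[C@H]([C@H]1C)[C@@H](OC(C)=O)[C@@]1(O)[C@H](/C=C(/C)CC[C@H]2OC(C)=O)OC(=O)[C@@H]1C | target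

Total step count: 34.
Longest linear sequence: 28 steps (steps 1–3, 5–11, 16–21 and 23–34, from prop-2-yn-1-ol).

Steps most likely to fail

1. Step 9. The boat-constrained [3,3] shift onto a fully substituted carbon may be slower than side reactions of the silyl ketene acetal (C-silylation, ionisation of the allylic C13–O bond) at the temperature it needs. The fallback is an open-chain Ireland–Claisen through a chair, followed by ring closure by metathesis. It sets out from 6 and 15 and comes back at 18.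
 - Enal 6 would be reduced (NaBH4, CeCl3, MeOH, 0 °C) to (Z)-4-[(4-methoxybenzyl)oxy]-3-methylbut-2-en-1-ol F1.
 - Lactone 15 would be ozonised with reductive work-up (O3, CH2Cl2/MeOH, −78 °C; NaBH4) to the 6-(hydroxymethyl) lactone F2, converted (I2, PPh3, imidazole) into the 6-(iodomethyl) lactone F3, and opened by zinc (Zn, AcOH/THF) in a reductive elimination to (3R,4R)-4-(methoxymethoxy)-3-methylhex-5-enoic acid F4.
 - Esterification (EDCI, DMAP) of F4 with F1 would give allyl ester F5.
 - Ireland–Claisen rearrangement of F5 (LiN(i-Pr)2, TBSCl, THF/DMPU, −78 °C to rt, then hydrolysis), using the ketene acetal with C11 cis to OSi and the Z allyl unit, should give the diene acid F6 with the required C1/C10 relationship.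
 - Ring-closing metathesis of the two vinyl groups of F6 (second-generation Grubbs catalyst RuCl2(=CHPh)(H2IMes)(PCy3), CH2Cl2, 40 °C) would return 18.
 - Facial control by C11 in this open-chain variant is expected to be only moderate, so diastereomers would be separated at F6.

2. Step 28. The addition that closes the ring may show poor facial selectivity at C7, and intermolecular coupling competes if dilution is insufficient. The fallback sets C7 by reduction instead of by the C–C bond formation. It sets out from the step 28 product mixture, that is 40 together with the C7 epimer of 40 F7, and comes back at 40.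
 - Oxidation of the allylic alcohols (MnO2, CH2Cl2, rt) would give the macrocyclic C7 enone F8.
 - Chelation-controlled 1,2-reduction (Zn(BH4)2, Et2O, −20 °C), with zinc bridging the C7 carbonyl and the C8 hydroxyl and hydride entering from the exocyclic face, should give the 7S alcohol 40.

3. Step 16. Slow coupling of two hindered partners may let reduction of the triflate and epimerisation of the aldehyde at C10 compete, and Felkin control at C9 may be incomplete. The fallback replaces the chromium-mediated coupling by a polar organocerium addition. It sets out from 26 (with 20) and comes back at 27.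
 - Palladium-catalysed stannylation of 26 ((Me3Sn)2, Pd(PPh3)4, LiCl, THF, 60 °C) would give (S)-{4-[(tert-butyldimethylsilyl)oxy]-3-methylbut-1-en-2-yl}trimethylstannane F9.
 - Treatment with MeLi and CeCl3 (THF, −78 °C) would give the alkenylcerium dichloride F10.
 - F10 is weakly basic and adds to hindered aldehydes, so addition to 20 at −78 °C should give 27 under the same Felkin–Anh control.

Further compounds
F1 | step 9 | (Z)-4-[(4-methoxybenzyl)oxy]-3-methylbut-2-en-1-ol | OC/C=C(/C)COCc1ccc(OC)cc1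
F2 | step 9 | 6-(hydroxymethyl) lactone (15 with CH2OH in place of the alkenyl group) | O=C1C[C@@H](C)[C@H](OCOC)[C@H](CO)O1
F3 | step 9 | 6-(iodomethyl) lactone | O=C1C[C@@H](C)[C@H](OCOC)[C@H](CI)O1
F4 | step 9 | (3R,4R)-4-(methoxymethoxy)-3-methylhex-5-enoic acid | OC(=O)C[C@@H](C)[C@H](OCOC)C=C
F5 | step 9 | (Z)-4-[(4-methoxybenzyl)oxy]-3-methylbut-2-enyl (3R,4R)-4-(methoxymethoxy)-3-methylhex-5-enoate | COc1ccc(COC/C(C)=C\COC(=O)C[C@@H](C)[C@H](OCOC)C=C)cc1
F6 | step 9 | diene acid (18 opened at C13=C14, with vinyl groups on C1 and C12) | C=C[C@](C)(COCc1ccc(OC)cc1)[C@H]([C@@H](C)[C@H](OCOC)C=C)C(O)=O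
F7 | step 28 | C7 epimer of 40 | COCO[C@@H]1C=C[C@@]2(C)[C@H]([C@H]1C)[C@@H](O[Si](C)(C)C(C)(C)C)[C@](O)([C@@H](C)CO[Si](C)(C)C(C)(C)C)[C@H](O)/C=C(/C)CC[C@H]2OC(C)=O
F8 | step 28 | macrocyclic C7 enone | COCO[C@@H]1C=C[C@@]2(C)[C@H]([C@H]1C)[C@@H](O[Si](C)(C)C(C)(C)C)[C@](O)([C@@H](C)CO[Si](C)(C)C(C)(C)C)C(=O)/C=C(/C)CC[C@H]2OC(C)=O
F9 | step 16 | (S)-{4-[(tert-butyldimethylsilyl)oxy]-3-methylbut-1-en-2-yl}trimethylstannane | C[C@@H](CO[Si](C)(C)C(C)(C)C)C(=C)[Sn](C)(C)C
F10 | step 16 | (S)-{4-[(tert-butyldimethylsilyl)oxy]-3-methylbut-1-en-2-yl}cerium dichloride | C[C@@H](CO[Si](C)(C)C(C)(C)C)C(=C)[Ce](Cl)Cl
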